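I decide to keep the books on the single product, and to count the substrate, the smaller charge in the flask.

| flask | substrate | reagent | remark | time |
|---|---|---|---|---|
| gamma | 12 mM | 19.8 mM | run made earlier |  |
| epsilon | 27 mM | 19.8 mM | run made earlier |  |
| beta | 18 mM | 40 mM | run made earlier |  |
| flask | 18 mM | 19.8 mM |  | 12 h |

| run | time / h | side product A / % | bis adduct / % |
|---|---|---|---|
| gamma | 1.33 | 60.3 | 0.4 |
| gamma | 2.50 | 60.5 | 0.3 |
| gamma | 4.00 | 60.5 | 0.2 |
| gamma | 5.00 | 60.9 | 0 |
| gamma | 6.00 | 59.3 | 0.5 |
| gamma | 8.00 | 60.8 | 0.4 |
| epsilon | 0.500 | 81.7 | 1.6 |
| epsilon | 1.00 | 82.7 | 0 |
| epsilon | 1.50 | 82.4 | 0 |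
| epsilon | 2.50 | 83.3 | 1.9 |
| epsilon | 4.00 | 83.6 | 0 |
| epsilon | 8.00 | 84.9 | 0.2 |
| beta | 0.500 | 52.4 | 0 |
| beta | 1.00 | 52.0 | 0 |
| beta | 2.00 | 52.1 | 0 |
| beta | 4.00 | 53.5 | 0.8 |
| beta | 8.00 | 52.1 | 0.4 |

(standard deviation of a reading: 1 percentage point)

- a species is counted by the substrate in it: one side product A counts as two
- what was read earlier has a scatter of 1 percentage point, one standard deviation
- steps thought possible: substrate + reagent -> single product + released group; reagent + single product -> bis adduct + released group; reagent + bis adduct -> triple product + released group; substrate + single product -> side product A; single product -> side product B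
- the reaction counts as stopped when no species that holds the substrate changes by six tenths of a point or more over the second half of the time

- which holds at 12 h: what has brought the reaction to rest, or that it has not come to rest (all of the substrate has reacted / the reagent has run out first / it is still moving)
- how much side product A there is at 12 h, in percent of the substrate charged

Why the single product? A substrate either takes up reagent and becomes single product, or a single product catches it and the two become side product A. With y the share in side product A, the caught single products over the escaped ones are z = y/(2·(1 − y)), the capture odds.

What do the runs give? Divide z by c(substrate)/c(reagent) as charged: this is the split number, an apparent selectivity factor. Gamma averages 60.4 %, which gives 1.26. Beta averages 52.4 %, giving 1.22. Epsilon averages 83.1 %, giving 1.80.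

Is it a constant? No: it stands higher in epsilon than in gamma, so I interpolate straight in c(substrate)/c(reagent) between these two runs. For the flask I reckon 1.48, hence y = 72.8 %.

Does the reagent last? If the whole remainder became triple product, the flask would need 1.18 reagent per substrate against 1.10 charged. That is the weak spot. Yet 3.94 % of the substrate going to side product B instead of triple product closes the gap, so I commit, narrowly, to substrate as the limiting reagent.

The forecast says all of the substrate has reacted and 72.5 %, below my 72.8 %: “The plateau therefore means substrate is used up.”

The flask gives all of the substrate has reacted and 72.7 %, with 6.3 % of the charged reagent still there.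

    substrate + reagent → single product + released group (k = 0.299 M⁻¹ s⁻¹)
    reagent + single product → bis adduct + released group (k = 0.524 M⁻¹ s⁻¹)
    reagent + bis adduct → triple product + released group (k = 0.590 M⁻¹ s⁻¹)
    substrate + single product → side product A (k = 1.62 M⁻¹ s⁻¹)
    single product → side product B (k = 0.00131 s⁻¹)

The flask's own split number is 1.47, between those of gamma and epsilon. The using up of reagent is part of what raises side product A in the flask: with that using up taken away, the flask gives 58.5 % against 72.7 %. For the neighbour flask with 34 mM of reagent, interpolation between beta and gamma gives a split number of 1.24 and so 56.8 %, and that flask stands at 57.1 %.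

The data come from a simulation on assumed constants; noise was put on by code.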